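## Retrosynthetic overview

1. The target is an aromatic ring A (2,6-dihydroxy-4-methoxyacetophenone unit) and a dienone ring B (acetylfilicinic acid unit) joined by one CH2.
2. Last bond, CH2–ring B: conjugate addition of acetylfilicinic acid to the o-quinone methide released from a ring A benzylic sulfonium salt.
3. Key bond, ring A–CH2: a [2,3]-sigmatropic shift of an aryloxysulfonium ylide instead of formaldehyde chemistry. The O-sulfonium phenol acts as an enolonium equivalent and accepts a sulfur-stabilised carbanion, so two carbons that are both nucleophilic in their normal reactivity are joined.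
4. Ring B comes from dearomatising gem-dimethylation of phloroacetophenone.
5. Ring order: no ring is built from open-chain material; ring B is made first by dearomatising a bought arene, and ring A is bought aromatic and kept.

Assumption: the SMILES has no stereocentre and no stereodefined double bond, so the target is achiral (drawn as one enol tautomer) and no enantiocontrol is needed; 1 and 4 are bought.

## Route

Step 1
Reactants: 1 2',4',6'-trihydroxyacetophenone
Product: 3 acetylfilicinic acid (2-acetyl-3,5-dihydroxy-4,4-dimethylcyclohexa-2,5-dien-1-one), via monomethyl ketone 2 (not isolated)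
Conditions: NaOMe (3.0 equiv), MeI (2.2 equiv), MeOH, 0 °C to rt, 16 h; then 1 M HCl
Reagents that add atoms: iodomethane, CI
Why: Riedl-type dearomatising C-methylation, in which the phloroglucinolate of 1 is methylated on carbon to 2 and a second methyl enters the same carbon, breaking the aromatic ring to give the vinylogous acid 3; no stereocentre is formed.

Step 2
Reactants: 4 2',6'-dihydroxy-4'-methoxyacetophenone
Product: 8 1-[2,6-dihydroxy-4-methoxy-3-(methylsulfanylmethyl)phenyl]ethan-1-one, via aryloxysulfonium chloride 5 (not isolated), via sulfonium ylide 6 (not isolated), via dienone 7 (not isolated)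
Conditions: NCS (1.05 equiv), Me2S (1.3 equiv), CH2Cl2, −25 °C, 30 min; add 4, −25 °C, 2 h; Et3N (2.2 equiv), −25 °C to rt
Reagents that add atoms: dimethyl sulfide, CSC
Why: Gassman ortho-alkylation (a Sommelet–Hauser-type [2,3]-sigmatropic rearrangement), in which the phenol oxygen of 4 attacks the sulfur of the Corey–Kim salt to give 5 (the ring now an enolonium equivalent), Et3N forms ylide 6, whose carbanion carbon is delivered through a five-membered transition state to the only free ortho carbon, and dienone 7 rearomatises to 8; the two ortho sites of symmetric 4 are equivalent and no lasting stereocentre is formed.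

Step 3
Reactants: 8 1-[2,6-dihydroxy-4-methoxy-3-(methylsulfanylmethyl)phenyl]ethan-1-one; 3 acetylfilicinic acid
Product: 11 2-acetyl-6-[(3-acetyl-2,4-dihydroxy-6-methoxyphenyl)methyl]-3,5-dihydroxy-4,4-dimethylcyclohexa-2,5-dien-1-one (the target), via sulfonium triflate 9 (not isolated), via o-quinone methide 10 (not isolated)
Conditions: MeOTf (1.05 equiv), CH2Cl2, 0 °C, 1 h; then 3 (1.5 equiv), iPr2NEt (2.5 equiv), MeCN, 0 °C to rt
Reagents that add atoms: none
Why: S-methylation makes the thioether a sulfonium leaving group, base-induced 1,4-elimination of Me2S gives o-quinone methide 10, and the enolate of 3 adds through its only unsubstituted ring carbon (Michael addition to an o-quinone methide) before tautomerisation restores ring A; no stereocentre is formed.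

## Compound list

1 | 2',4',6'-trihydroxyacetophenone (phloroacetophenone) | CC(=O)c1c(O)cc(O)cc1O | starting material
2 | 2',4',6'-trihydroxy-3'-methylacetophenone (not isolated) | CC(=O)c1c(O)cc(O)c(C)c1O | intermediate
3 | acetylfilicinic acid, 2-acetyl-3,5-dihydroxy-4,4-dimethylcyclohexa-2,5-dien-1-one | CC(=O)C1=C(O)C(C)(C)C(O)=CC1=O | intermediate
4 | 2',6'-dihydroxy-4'-methoxyacetophenone | COc1cc(O)c(C(C)=O)c(O)c1 | starting material
5 | (2-acetyl-3-hydroxy-5-methoxyphenoxy)dimethylsulfonium chloride (not isolated) | COc1cc(O)c(C(C)=O)c(O[S+](C)C)c1.[Cl-] | intermediate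
6 | (2-acetyl-3-hydroxy-5-methoxyphenoxy)(methyl)sulfonium methylide (not isolated) | COc1cc(O)c(C(C)=O)c(O[S+](C)[CH2-])c1 | intermediate
7 | 2-acetyl-3-hydroxy-5-methoxy-6-(methylsulfanylmethyl)cyclohexa-2,4-dien-1-one (racemic, not isolated) | CSCC1C(=O)C(C(C)=O)=C(O)C=C1OC | intermediate
8 | 1-[2,6-dihydroxy-4-methoxy-3-(methylsulfanylmethyl)phenyl]ethan-1-one | COc1cc(O)c(C(C)=O)c(O)c1CSC | intermediate
9 | [(3-acetyl-2,4-dihydroxy-6-methoxyphenyl)methyl]dimethylsulfonium triflate (not isolated) | COc1cc(O)c(C(C)=O)c(O)c1C[S+](C)C.[O-]S(=O)(=O)C(F)(F)F | intermediate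
10 | 2-acetyl-3-hydroxy-5-methoxy-6-methylidenecyclohexa-2,4-dien-1-one (o-quinone methide, not isolated) | C=C1C(=O)C(C(C)=O)=C(O)C=C1OC | intermediate
11 | 2-acetyl-6-[(3-acetyl-2,4-dihydroxy-6-methoxyphenyl)methyl]-3,5-dihydroxy-4,4-dimethylcyclohexa-2,5-dien-1-one | COc1cc(O)c(C(C)=O)c(O)c1CC1=C(O)C(C)(C)C(O)=C(C(C)=O)C1=O | target

## Step count and risks

Total step count: 3. Longest linear sequence: 2 steps (1 → 3 → 11, or 4 → 8 → 11).

Steps most likely to fail, most risky first:

**Step 2.** Ring A is very electron-rich, so ring chlorination, sulfur attack by ring carbon (a carbon-bound sulfonium salt) or double alkylation can compete with the [2,3] shift. The fallback sets out from 4 and comes back at 8. It keeps the same polarity but uses cross-coupling: N-iodosuccinimide (MeCN, 0 °C) gives 1-(2,6-dihydroxy-3-iodo-4-methoxyphenyl)ethan-1-one F1, in which the ring carbon is the electrophile. Stille coupling of F1 with tributyl(methylsulfanylmethyl)stannane, the tin form of the sulfur-stabilised carbanion (Pd(P(t-Bu)3)2, zerovalent palladium, 5 mol %, dioxane, 90 °C), then gives 8.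

**Step 3.** Quinone methide 10 can oligomerise, attack the free ring A carbon of 11, or alkylate 3 on oxygen. The fallback sets out from 4 and comes back at 11, and avoids the free quinone methide. The same sulfonium [2,3] shift is run on 4 with 1,3-dithiane in place of Me2S (NCS, CH2Cl2, −25 °C; then Et3N), so the ylide carbon is a masked formyl anion; this gives 1-[3-(1,3-dithian-2-yl)-2,6-dihydroxy-4-methoxyphenyl]ethan-1-one F2. MeI and CaCO3 in aqueous MeCN (40 °C) unmask it to 3-acetyl-2,4-dihydroxy-6-methoxybenzaldehyde F3. F3 and 3 are then joined by three-component reductive alkylation (Hantzsch ester, L-proline 10 mol %, CH2Cl2, rt): Knoevenagel condensation gives 2-acetyl-6-[(3-acetyl-2,4-dihydroxy-6-methoxyphenyl)methylidene]-5-hydroxy-4,4-dimethylcyclohex-5-ene-1,3-dione F4, which is reduced in the flask by hydride transfer to 11.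

**Step 1.** Mono-, di-, tri- and tetramethylated products and O-methyl ethers can form together and lower the yield of 3. The fallback sets out from 1 and comes back at 3, and blocks the second ring carbon first. Friedel–Crafts acetylation of 1 (Ac2O, BF3·OEt2, 90 °C) gives 2,4-diacetylphloroglucinol F5. Its single free ring carbon is gem-dimethylated (MeI, NaOMe, MeOH, rt) to 2,4-diacetyl-3,5-dihydroxy-6,6-dimethylcyclohexa-2,4-dien-1-one F6. One of the two equivalent acetyl groups is then removed by retro-Claisen cleavage (85% H2SO4, 80 °C, short time) to return 3.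

Further compounds

F1 | step 2 | 1-(2,6-dihydroxy-3-iodo-4-methoxyphenyl)ethan-1-one | COc1cc(O)c(C(C)=O)c(O)c1I
F2 | step 3 | 1-[3-(1,3-dithian-2-yl)-2,6-dihydroxy-4-methoxyphenyl]ethan-1-one | COc1cc(O)c(C(C)=O)c(O)c1C1SCCCS1
F3 | step 3 | 3-acetyl-2,4-dihydroxy-6-methoxybenzaldehyde | COc1cc(O)c(C(C)=O)c(O)c1C=O
F4 | step 3 | 2-acetyl-6-[(3-acetyl-2,4-dihydroxy-6-methoxyphenyl)methylidene]-5-hydroxy-4,4-dimethylcyclohex-5-ene-1,3-dione (alkene geometry not defined, not isolated) | COc1cc(O)c(C(C)=O)c(O)c1C=C1C(=O)C(C)(C)C(O)=C(C(C)=O)C1=O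
F5 | step 1 | 2,4-diacetylphloroglucinol | CC(=O)c1c(O)cc(O)c(C(C)=O)c1O
F6 | step 1 | 2,4-diacetyl-3,5-dihydroxy-6,6-dimethylcyclohexa-2,4-dien-1-one | CC(=O)C1=C(O)C(C(C)=O)=C(O)C(C)(C)C1=O
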